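**Plan**

1. Numbering: chromone O1, C2, C3, C4, C4a–C8a (ring C fused to ring A); ring B is C1'–C6' with the ring D furan oxygen on C2'; ring E is the pyran on O7/C8; ring F is the pyran on C3'/C4' with carbinol carbons C3''' and C4'''.
2. Retrosynthesis: remove the three protecting groups; cut the ring D bond O–C2' (the C4 carbonyl goes back to a 4-methoxycoumarin with C2'–H and a free C5'–OH); cut C3–C1' (Suzuki–Miyaura). In the ring A/E half cut O1–C2 and C2–C3 (carbonate Claisen), ring E, and the acetyl C–C bond. In the ring B/F half cut C1'–B, the epoxide-derived C–O bonds and ring F (propargyl Claisen).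
3. Forward: ring A is built from 2,4,6-trihydroxybenzaldehyde through a symmetrical tosylate that fixes which oxygen becomes O1. Ring E closes in step 4 and ring C (as a 4-hydroxycoumarin) in step 7. Ring F closes on catechol-derived ring B in step 12. The halves are joined at C3–C1' in step 17 and ring D closes last in step 19.
4. Stereochemistry: one Jacobsen–Katsuki epoxidation of the ring F chromene sets C3''' (R) directly and C4''' (S) by inversion on hydrolysis; the trans-diol is carried as its diacetate.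
5. Enabling feature: ring B has its only free hydroxyl on C5', para to C2'–H, and C2' is ortho to the C1'–C3 bond. Oxidising the C5' phenol therefore makes C2' electrophilic within reach of the carbonyl oxygen on C2, while the O4 methyl ether leaves that oxygen as the only internal nucleophile.

Key step: step 19

Assumption: the (R,R)-salen manganese chloride catalyst is taken to give the (3R,4R)-epoxide of the 2,2-dimethylchromene, the facial sense established for this substrate class.

**Route**

Step 1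
Reactants: 1 2,4,6-trihydroxybenzaldehyde
Product: 2 4-formyl-3,5-dihydroxyphenyl 4-methylbenzenesulfonate
Conditions: TsCl (1.0 equiv), K2CO3, acetone, 0 °C to rt
Reagents that add atoms: 4-methylbenzenesulfonyl chloride, Cc1ccc(cc1)S(Cl)(=O)=O
Why: Chemoselective O-sulfonylation: both ortho hydroxyls are tied up in hydrogen bonds to the formyl group, so only the para hydroxyl should be tosylated, and this tosylate marks the oxygen that will become O1.

Step 2
Reactants: 2 4-formyl-3,5-dihydroxyphenyl 4-methylbenzenesulfonate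
Product: 4 3,5-dihydroxy-4-methylphenyl 4-methylbenzenesulfonate, via benzylic alcohol 3 (not isolated)
Conditions: Et3SiH (3 equiv), TFA, CH2Cl2, 0 °C to rt
Reagents that add atoms: none
Why: Ionic hydrogenation: the ortho hydroxyls stabilise the benzylic cation formed from alcohol 3, which the silane reduces, so the formyl carbon becomes the future C6 methyl group and a symmetrical resorcinol results.

Step 3
Reactants: 4 3,5-dihydroxy-4-methylphenyl 4-methylbenzenesulfonate
Product: 5 2-acetyl-3,5-dihydroxy-4-methylphenyl 4-methylbenzenesulfonate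
Conditions: AcOH, BF3·OEt2, 90 °C; then aq. NaOAc
Reagents that add atoms: acetic acid, CC(O)=O
Why: Friedel–Crafts acylation of a resorcinol (Nencki type); the two open ring positions are equivalent by symmetry, so a single ketone should form with its acetyl group between a free hydroxyl and the tosyloxy group.

Step 4
Reactants: 5 2-acetyl-3,5-dihydroxy-4-methylphenyl 4-methylbenzenesulfonate; 6 3-methylbut-2-enal
Product: 7 6-acetyl-7-hydroxy-2,2,8-trimethyl-2H-chromen-5-yl 4-methylbenzenesulfonate
Conditions: ethylenediammonium diacetate (10 mol%), xylene, 140 °C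
Reagents that add atoms: none
Why: Chromene annulation (amine-catalysed Knoevenagel-type condensation at the ring carbon, dehydration to an ortho-quinone methide, oxa-6π electrocyclisation); the only free ring carbon lies between the unchelated hydroxyl and the tosylated oxygen, so ring E can close in one direction only.

Step 5
Reactants: 7 6-acetyl-7-hydroxy-2,2,8-trimethyl-2H-chromen-5-yl 4-methylbenzenesulfonate
Product: 8 6-acetyl-7-(methoxymethoxy)-2,2,8-trimethyl-2H-chromen-5-yl 4-methylbenzenesulfonate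
Conditions: NaH, MOMCl, DMF, 0 °C
Reagents that add atoms: chloromethyl methyl ether, COCCl
Why: Williamson ether synthesis on the sodium phenoxide; the one remaining hydroxyl, chelated to the ketone and flanked by the methyl group, is the future C5–OH and takes the methoxymethyl group.

Step 6
Reactants: 8 6-acetyl-7-(methoxymethoxy)-2,2,8-trimethyl-2H-chromen-5-yl 4-methylbenzenesulfonate
Product: 9 1-[5-hydroxy-7-(methoxymethoxy)-2,2,8-trimethyl-2H-chromen-6-yl]ethan-1-one
Conditions: KOH, MeOH/H2O (4:1), 65 °C; then 1 M HCl to pH 5 at 0 °C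
Reagents that add atoms: none
Why: Alkaline hydrolysis of an aryl sulfonate by attack of hydroxide at sulfur, which spares the acetal, the chromene and the ketone and frees the phenol next to ring E that is to become O1.

Step 7
Reactants: 9 1-[5-hydroxy-7-(methoxymethoxy)-2,2,8-trimethyl-2H-chromen-6-yl]ethan-1-one
Product: 10 4-hydroxy-5-(methoxymethoxy)-6,8,8-trimethyl-2H,8H-pyrano[2,3-f]chromen-2-one
Conditions: NaH (4 equiv), (EtO)2CO, toluene, 110 °C; then 1 M HCl to pH 4 at 0 °C
Reagents that add atoms: diethyl carbonate, CCOC(=O)OCC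
Why: Claisen condensation of the ketone enolate with diethyl carbonate followed by lactonisation onto the single free phenoxide, the standard route from 2-hydroxyacetophenones to 4-hydroxycoumarins, closes ring C.

Step 8
Reactants: 10 4-hydroxy-5-(methoxymethoxy)-6,8,8-trimethyl-2H,8H-pyrano[2,3-f]chromen-2-one
Product: 11 3-bromo-4-hydroxy-5-(methoxymethoxy)-6,8,8-trimethyl-2H,8H-pyrano[2,3-f]chromen-2-one
Conditions: NBS (1.0 equiv), CH2Cl2, 0 °C
Reagents that add atoms: N-bromosuccinimide, BrN1C(=O)CCC1=O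
Why: Electrophilic bromination at C3 of the enolised β-keto lactone, which is far more nucleophilic than the ring E double bond, so one equivalent of NBS at 0 °C should halogenate C3 alone.

Step 9
Reactants: 11 3-bromo-4-hydroxy-5-(methoxymethoxy)-6,8,8-trimethyl-2H,8H-pyrano[2,3-f]chromen-2-one
Product: 12 3-bromo-4-methoxy-5-(methoxymethoxy)-6,8,8-trimethyl-2H,8H-pyrano[2,3-f]chromen-2-one
Conditions: Me2SO4, K2CO3, acetone, 56 °C
Reagents that add atoms: dimethyl sulfate, COS(=O)(=O)OC
Why: O-Methylation of the ambident coumarin anion with dimethyl sulfate and K2CO3, conditions that deliver 4-methoxycoumarins, fixes O4 as the blocked oxygen before the coupling.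

Step 10
Reactants: 13 catechol
Product: 14 2-[(triisopropylsilyl)oxy]phenol
Conditions: NaH (1.0 equiv), THF, 0 °C; TIPSCl (1.0 equiv)
Reagents that add atoms: chlorotri(propan-2-yl)silane, CC(C)[Si](Cl)(C(C)C)C(C)C
Why: Monosilylation of the catechol monoanion; the bulk of the first triisopropylsilyl group disfavours a second silylation, and this ether is the protected C5'–OH.

Step 11
Reactants: 14 2-[(triisopropylsilyl)oxy]phenol; 15 3-chloro-3-methylbut-1-yne
Product: 16 triisopropyl{2-[(2-methylbut-3-yn-2-yl)oxy]phenoxy}silane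
Conditions: DBU, CuCl2·2H2O (0.5 mol%), MeCN, 0 °C
Reagents that add atoms: none
Why: Copper-catalysed propargylic etherification of a phenol with a tertiary propargylic chloride, the established way to 1,1-dimethylpropargyl aryl ethers.

Step 12
Reactants: 16 triisopropyl{2-[(2-methylbut-3-yn-2-yl)oxy]phenoxy}silane
Product: 17 [(2,2-dimethyl-2H-chromen-8-yl)oxy]triisopropylsilane
Conditions: N,N-diethylaniline, 190 °C
Reagents that add atoms: none
Why: Aromatic propargyl Claisen rearrangement, 1,5-hydrogen shift and oxa-6π electrocyclisation; only one ortho position is free (the other carries the silyloxy group), so ring F closes at the carbon that becomes C3'.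

Step 13
Reactants: 17 [(2,2-dimethyl-2H-chromen-8-yl)oxy]triisopropylsilane
Product: 18 (3R,4R)-3,4-epoxy-2,2-dimethyl-8-[(triisopropylsilyl)oxy]-3,4-dihydro-2H-chromene
Conditions: (R,R)-N,N'-bis(3,5-di-tert-butylsalicylidene)-1,2-cyclohexanediaminomanganese chloride (4 mol%), 4-phenylpyridine N-oxide, aq. NaOCl (pH 11.3), CH2Cl2, 0 °C
Reagents that add atoms: sodium hypochlorite, [Na+].[O-]Cl
Why: Jacobsen–Katsuki epoxidation, for which cis-configured 2,2-dimethylchromenes are the best substrates; the (R,R) catalyst directs oxygen to one face and gives the (3R,4R)-epoxide, which fixes C3''' for good.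

Step 14
Reactants: 18 (3R,4R)-3,4-epoxy-2,2-dimethyl-8-[(triisopropylsilyl)oxy]-3,4-dihydro-2H-chromene
Product: 19 (3R,4S)-2,2-dimethyl-8-[(triisopropylsilyl)oxy]chromane-3,4-diol
Conditions: 0.5 M H2SO4, acetone/H2O, 0 °C to rt
Reagents that add atoms: water, O
Why: Acid-catalysed epoxide hydrolysis: water opens the protonated epoxide at the benzylic carbon from the face opposite the leaving oxygen, so C4 is inverted while C3 is untouched and the trans-(3R,4S)-diol should result.

Step 15
Reactants: 19 (3R,4S)-2,2-dimethyl-8-[(triisopropylsilyl)oxy]chromane-3,4-diol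
Product: 20 (3R,4S)-2,2-dimethyl-8-[(triisopropylsilyl)oxy]chromane-3,4-diyl diacetate
Conditions: Ac2O, pyridine, DMAP (cat.), rt to 40 °C
Reagents that add atoms: acetic anhydride, CC(=O)OC(C)=O
Why: DMAP-catalysed acetylation; the diacetate shields the glycol from cleavage by PhI(OAc)2 later and is removable by mild methanolysis at the end.

Step 16
Reactants: 20 (3R,4S)-2,2-dimethyl-8-[(triisopropylsilyl)oxy]chromane-3,4-diyl diacetate
Product: 21 (3R,4S)-2,2-dimethyl-6-(4,4,5,5-tetramethyl-1,3,2-dioxaborolan-2-yl)-8-[(triisopropylsilyl)oxy]chromane-3,4-diyl diacetate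
Conditions: [Ir(OMe)(cod)]2 (1.5 mol%), 4,4'-di-tert-butyl-2,2'-bipyridine (3 mol%), B2pin2 (1.0 equiv), THF, 70 °C
Reagents that add atoms: bis(pinacolato)diboron, CC1(C)OB(OC1(C)C)B1OC(C)(C)C(C)(C)O1
Why: Iridium-catalysed aromatic C–H borylation under steric control: C6 is the only ring C–H without an ortho substituent, so boron enters at the future C1'.

Step 17
Reactants: 12 3-bromo-4-methoxy-5-(methoxymethoxy)-6,8,8-trimethyl-2H,8H-pyrano[2,3-f]chromen-2-one; 21 (3R,4S)-2,2-dimethyl-6-(4,4,5,5-tetramethyl-1,3,2-dioxaborolan-2-yl)-8-[(triisopropylsilyl)oxy]chromane-3,4-diyl diacetate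
Product: 22 (3R,4S)-6-[4-methoxy-5-(methoxymethoxy)-6,8,8-trimethyl-2-oxo-2H,8H-pyrano[2,3-f]chromen-3-yl]-2,2-dimethyl-8-[(triisopropylsilyl)oxy]chromane-3,4-diyl diacetate
Conditions: Pd(OAc)2 (5 mol%), SPhos (10 mol%), K3PO4, toluene/H2O (10:1), 60 °C
Reagents that add atoms: none
Why: Suzuki–Miyaura coupling of the 3-bromo-4-methoxycoumarin (an electron-poor vinyl bromide) with the unhindered arylboronate under a phosphate base that should leave acetates, silyl ether and enol ether intact; it forms C3–C1'.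

Step 18
Reactants: 22 (3R,4S)-6-[4-methoxy-5-(methoxymethoxy)-6,8,8-trimethyl-2-oxo-2H,8H-pyrano[2,3-f]chromen-3-yl]-2,2-dimethyl-8-[(triisopropylsilyl)oxy]chromane-3,4-diyl diacetate
Product: 23 (3R,4S)-8-hydroxy-6-[4-methoxy-5-(methoxymethoxy)-6,8,8-trimethyl-2-oxo-2H,8H-pyrano[2,3-f]chromen-3-yl]-2,2-dimethylchromane-3,4-diyl diacetate
Conditions: TBAF (1.1 equiv), AcOH (1.2 equiv), THF, 0 °C
Reagents that add atoms: none
Why: Fluoride cleavage of the aryl silyl ether, buffered with acetic acid so that the acetates and the 4-methoxycoumarin are untouched, frees the C5' phenol needed for oxidation.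

Step 19
Reactants: 23 (3R,4S)-8-hydroxy-6-[4-methoxy-5-(methoxymethoxy)-6,8,8-trimethyl-2-oxo-2H,8H-pyrano[2,3-f]chromen-3-yl]-2,2-dimethylchromane-3,4-diyl diacetate
Product: 25 5-O-methoxymethyl ether 3''',4'''-diacetate of the target (coumaronochromone with free C5'–OH), via 4-methoxybenzopyrylium acetate 24 (not isolated)
Conditions: PhI(OAc)2 (1.05 equiv), HFIP/CH2Cl2 (1:1), −10 to 0 °C; then sat. aq. NaHCO3, rt
Reagents that add atoms: water, O
Why: Proposed new method: ligand exchange of the C5' phenol on PhI(OAc)2 and loss of iodobenzene generate a phenoxenium-type cation with positive charge at the para carbon C2', the carbonyl oxygen on C2 of the 4-methoxycoumarin adds to C2', the C2' proton is lost so that ring B regains aromaticity as the C5' phenol, and the 2-aryloxy-4-methoxybenzopyrylium salt 24 is hydrolysed at C4 during the bicarbonate work-up with loss of methanol to leave the chromone carbonyl. The closest known reactions are PhI(OAc)2-mediated dearomatising cyclisations of phenols onto tethered oxygen nucleophiles (spirolactonisation, cycloetherification) and the oxidative cyclisation of 3-aryl-4-hydroxycoumarins to coumestans; a lactone carbonyl oxygen attacking an unsubstituted para carbon with later O-dealkylation has no direct precedent. Ring D, the only ring formed, closes by five-membered exo attack of oxygen on the cationic C2' (ring atoms O, C2, C3, C1', C2'). No stereocentre is created, and C3''' and C4''' are bystanders whose acetates prevent glycol cleavage. The step needs O2 rather than O4 as nucleophile, secured by the O4 methyl ether that rules out the coumestan; attack at C2' rather than C6' or C4', favoured because para capture of a phenoxenium ion is preferred over ortho capture and because the non-nucleophilic fluoroalcohol offers no external nucleophile for ketalisation at the alkoxy-bearing C4'; and oxidation of ring B rather than ring A, secured by the methoxymethyl ether on C5–O.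

Step 20
Reactants: 25 5-O-methoxymethyl ether 3''',4'''-diacetate of the target
Product: 26 3''',4'''-diacetate of the target
Conditions: 2 M aq. HCl, THF, 25 °C
Reagents that add atoms: none
Why: Acid-catalysed acetal hydrolysis; a methoxymethyl ether peri to the chromone carbonyl is unusually labile (the freed phenol hydrogen-bonds to C4=O), so dilute acid at room temperature should suffice without ionising the benzylic acetate at C4'''.

Step 21
Reactants: 26 3''',4'''-diacetate of the target
Product: 27 CNP0351839.1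
Conditions: K2CO3 (0.5 equiv), MeOH, 0 °C to rt; then aq. NH4Cl
Reagents that add atoms: none
Why: Base-catalysed transesterification (Zemplén type) removes both acetates by acyl–oxygen cleavage, so no bond to C3''' or C4''' is broken and the trans-(3'''R,4'''S) configuration is retained, giving the target.

**Compound list**

1 | 2,4,6-trihydroxybenzaldehyde | O=Cc1c(O)cc(O)cc1O | starting material
2 | 4-formyl-3,5-dihydroxyphenyl 4-methylbenzenesulfonate | O=Cc1c(O)cc(OS(=O)(=O)c2ccc(C)cc2)cc1O | intermediate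
3 | 3,5-dihydroxy-4-(hydroxymethyl)phenyl 4-methylbenzenesulfonate (benzylic alcohol, not isolated) | OCc1c(O)cc(OS(=O)(=O)c2ccc(C)cc2)cc1O | intermediate
4 | 3,5-dihydroxy-4-methylphenyl 4-methylbenzenesulfonate | Cc1c(O)cc(OS(=O)(=O)c2ccc(C)cc2)cc1O | intermediate
5 | 2-acetyl-3,5-dihydroxy-4-methylphenyl 4-methylbenzenesulfonate | CC(=O)c1c(O)c(C)c(O)cc1OS(=O)(=O)c1ccc(C)cc1 | intermediate
6 | 3-methylbut-2-enal | CC(C)=CC=O | starting material
7 | 6-acetyl-7-hydroxy-2,2,8-trimethyl-2H-chromen-5-yl 4-methylbenzenesulfonate | CC(=O)c1c(O)c(C)c2OC(C)(C)C=Cc2c1OS(=O)(=O)c1ccc(C)cc1 | intermediate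
8 | 6-acetyl-7-(methoxymethoxy)-2,2,8-trimethyl-2H-chromen-5-yl 4-methylbenzenesulfonate | CC(=O)c1c(OCOC)c(C)c2OC(C)(C)C=Cc2c1OS(=O)(=O)c1ccc(C)cc1 | intermediate
9 | 1-[5-hydroxy-7-(methoxymethoxy)-2,2,8-trimethyl-2H-chromen-6-yl]ethan-1-one | CC(=O)c1c(OCOC)c(C)c2OC(C)(C)C=Cc2c1O | intermediate
10 | 4-hydroxy-5-(methoxymethoxy)-6,8,8-trimethyl-2H,8H-pyrano[2,3-f]chromen-2-one | COCOc1c(C)c2OC(C)(C)C=Cc2c2oc(=O)cc(O)c12 | intermediate
11 | 3-bromo-4-hydroxy-5-(methoxymethoxy)-6,8,8-trimethyl-2H,8H-pyrano[2,3-f]chromen-2-one | COCOc1c(C)c2OC(C)(C)C=Cc2c2oc(=O)c(Br)c(O)c12 | intermediate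
12 | 3-bromo-4-methoxy-5-(methoxymethoxy)-6,8,8-trimethyl-2H,8H-pyrano[2,3-f]chromen-2-one | COCOc1c(C)c2OC(C)(C)C=Cc2c2oc(=O)c(Br)c(OC)c12 | intermediate
13 | catechol (benzene-1,2-diol) | Oc1ccccc1O | starting material
14 | 2-[(triisopropylsilyl)oxy]phenol | CC(C)[Si](Oc1ccccc1O)(C(C)C)C(C)C | intermediate
15 | 3-chloro-3-methylbut-1-yne | CC(C)(Cl)C#C | starting material
16 | triisopropyl{2-[(2-methylbut-3-yn-2-yl)oxy]phenoxy}silane | CC(C)[Si](Oc1ccccc1OC(C)(C)C#C)(C(C)C)C(C)C | intermediate
17 | [(2,2-dimethyl-2H-chromen-8-yl)oxy]triisopropylsilane | CC(C)[Si](Oc1cccc2C=CC(C)(C)Oc12)(C(C)C)C(C)C | intermediate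
18 | (3R,4R)-3,4-epoxy-2,2-dimethyl-8-[(triisopropylsilyl)oxy]-3,4-dihydro-2H-chromene | CC(C)[Si](Oc1cccc2[C@H]3O[C@H]3C(C)(C)Oc12)(C(C)C)C(C)C | intermediate
19 | (3R,4S)-2,2-dimethyl-8-[(triisopropylsilyl)oxy]chromane-3,4-diol (trans) | CC(C)[Si](Oc1cccc2[C@H](O)[C@@H](O)C(C)(C)Oc12)(C(C)C)C(C)C | intermediate
20 | (3R,4S)-2,2-dimethyl-8-[(triisopropylsilyl)oxy]chromane-3,4-diyl diacetate | CC(C)[Si](Oc1cccc2[C@H](OC(C)=O)[C@@H](OC(C)=O)C(C)(C)Oc12)(C(C)C)C(C)C | intermediate
21 | (3R,4S)-2,2-dimethyl-6-(4,4,5,5-tetramethyl-1,3,2-dioxaborolan-2-yl)-8-[(triisopropylsilyl)oxy]chromane-3,4-diyl diacetate | CC(C)[Si](Oc1cc(B3OC(C)(C)C(C)(C)O3)cc2[C@H](OC(C)=O)[C@@H](OC(C)=O)C(C)(C)Oc12)(C(C)C)C(C)C | intermediate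
22 | (3R,4S)-6-[4-methoxy-5-(methoxymethoxy)-6,8,8-trimethyl-2-oxo-2H,8H-pyrano[2,3-f]chromen-3-yl]-2,2-dimethyl-8-[(triisopropylsilyl)oxy]chromane-3,4-diyl diacetate | COCOc1c(C)c2OC(C)(C)C=Cc2c2oc(=O)c(-c3cc(O[Si](C(C)C)(C(C)C)C(C)C)c4OC(C)(C)[C@H](OC(C)=O)[C@@H](OC(C)=O)c4c3)c(OC)c12 | intermediate
23 | (3R,4S)-8-hydroxy-6-[4-methoxy-5-(methoxymethoxy)-6,8,8-trimethyl-2-oxo-2H,8H-pyrano[2,3-f]chromen-3-yl]-2,2-dimethylchromane-3,4-diyl diacetate (3-aryl-4-methoxycoumarin with free C5'–OH) | COCOc1c(C)c2OC(C)(C)C=Cc2c2oc(=O)c(-c3cc(O)c4OC(C)(C)[C@H](OC(C)=O)[C@@H](OC(C)=O)c4c3)c(OC)c12 | intermediate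
24 | 4-methoxybenzopyrylium acetate formed by O–C2' closure (not isolated) | Cc1c2c(c3[o+]c4oc5c6c(c(O)cc5c4c(OC)c3c1OCOC)OC(C)(C)[C@H](OC(C)=O)[C@H]6OC(C)=O)C=CC(C)(C)O2.CC(=O)[O-] | intermediate
25 | 5-O-methoxymethyl ether 3''',4'''-diacetate of the target | Cc1c2c(c3oc4oc5c6c(c(O)cc5c4c(=O)c3c1OCOC)OC(C)(C)[C@H](OC(C)=O)[C@H]6OC(C)=O)C=CC(C)(C)O2 | intermediate
26 | 3''',4'''-diacetate of the target | Cc1c2c(c3oc4oc5c6c(c(O)cc5c4c(=O)c3c1O)OC(C)(C)[C@H](OC(C)=O)[C@H]6OC(C)=O)C=CC(C)(C)O2 | intermediate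
27 | CNP0351839.1: 5,5'-dihydroxy-6-methylcoumaronochromone with a 2,2-dimethyl-2H-pyran on O7/C8 and a (3'''R,4'''S)-3,4-dihydroxy-2,2-dimethyl-3,4-dihydro-2H-pyran on C3'/C4' | Cc1c2c(c3oc4oc5c6c(c(O)cc5c4c(=O)c3c1O)OC(C)(C)[C@H](O)[C@H]6O)C=CC(C)(C)O2 | target

**Totals**

Total step count: 21. Longest linear sequence: 14 steps (steps 1–9, then 17–21).

**Three steps most likely to fail**

Step 19 (the proposed new method). The oxidised ring B may be captured at C6' (ortho to the phenol oxygen) instead of C2'. The product, itself a para-alkoxyphenol, may be oxidised further to a quinone. Water may also open the pyrylium ion at C2 instead of C4. The fallback uses known chemistry and closes ring D from a 2'-hydroxyisoflavone by DDQ dehydrogenative cyclisation. It sets out from acetophenone 9 and boronate 21 and comes back to the route at 25. Condensation of 9 with N,N-dimethylformamide dimethyl acetal should give enaminone F1, and iodine in methanol should close it to 3-iodochromone F2 with loss of dimethylamine. Suzuki–Miyaura coupling of F2 with 21 (Pd(dppf)Cl2, K3PO4) should give silyl-protected isoflavone F3, and buffered TBAF should free phenol isoflavone F4. Teuber oxidation with (KSO3)2NO should convert this para-unsubstituted phenol into 2',5'-quinone F5, and Na2S2O4 should reduce it to hydroquinone F6, which is kept neutral. TIPSCl and imidazole should silylate the unhindered, non-chelated C5' hydroxyl to give 2'-hydroxyisoflavone F7. DDQ in dioxane should then effect the established dehydrogenative cyclisation to silylated coumaronochromone F8, and buffered TBAF returns the route at 25.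

Step 4. Carbon–carbon bond formation may be sluggish at a ring carbon flanked by the electron-withdrawing tosyloxy group, with self-condensation of the enal taking over. The fallback sets out from 5 and comes back at 7. The unchelated hydroxyl of 5 is alkylated with 15 (K2CO3, KI, acetone, 56 °C) to give propargyl ether F9. Thermal aromatic Claisen rearrangement in N,N-diethylaniline at 190 °C, which can only reach the one free ortho carbon, should give 7.

Step 14. Stereochemical fidelity may be lost at the benzylic carbon if the protonated epoxide opens through a free benzylic cation, so that water also enters syn. The fallback sets out from 18 and comes back at 19, and fixes C4 by reduction instead of by epoxide opening. The hydrolysis mixture, which then contains cis-diol F10 beside 19, is oxidised at the benzylic carbinol with MnO2 in CH2Cl2 to the single hydroxy ketone F11. Hydroxyl-directed reduction with Me4NBH(OAc)3 in MeCN/AcOH (Evans–Saksena type), in which hydride is delivered from the face of the C3 hydroxyl, should return trans-diol 19.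

**Further compounds**

F1 | step 19 | (E)-3-(dimethylamino)-1-[5-hydroxy-7-(methoxymethoxy)-2,2,8-trimethyl-2H-chromen-6-yl]prop-2-en-1-one | CN(C)/C=C/C(=O)c1c(OCOC)c(C)c2OC(C)(C)C=Cc2c1O
F2 | step 19 | 3-iodo-5-(methoxymethoxy)-6,8,8-trimethyl-4H,8H-pyrano[2,3-f]chromen-4-one | COCOc1c(C)c2OC(C)(C)C=Cc2c2occ(I)c(=O)c12
F3 | step 19 | (3R,4S)-6-[5-(methoxymethoxy)-6,8,8-trimethyl-4-oxo-4H,8H-pyrano[2,3-f]chromen-3-yl]-2,2-dimethyl-8-[(triisopropylsilyl)oxy]chromane-3,4-diyl diacetate | COCOc1c(C)c2OC(C)(C)C=Cc2c2occ(-c3cc(O[Si](C(C)C)(C(C)C)C(C)C)c4OC(C)(C)[C@H](OC(C)=O)[C@@H](OC(C)=O)c4c3)c(=O)c12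
F4 | step 19 | (3R,4S)-8-hydroxy-6-[5-(methoxymethoxy)-6,8,8-trimethyl-4-oxo-4H,8H-pyrano[2,3-f]chromen-3-yl]-2,2-dimethylchromane-3,4-diyl diacetate | COCOc1c(C)c2OC(C)(C)C=Cc2c2occ(-c3cc(O)c4OC(C)(C)[C@H](OC(C)=O)[C@@H](OC(C)=O)c4c3)c(=O)c12
F5 | step 19 | (3R,4S)-6-[5-(methoxymethoxy)-6,8,8-trimethyl-4-oxo-4H,8H-pyrano[2,3-f]chromen-3-yl]-2,2-dimethyl-5,8-dioxo-3,4,5,8-tetrahydro-2H-chromene-3,4-diyl diacetate | COCOc1c(C)c2OC(C)(C)C=Cc2c2occ(C3=CC(=O)C4=C([C@H](OC(C)=O)[C@@H](OC(C)=O)C(C)(C)O4)C3=O)c(=O)c12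
F6 | step 19 | (3R,4S)-5,8-dihydroxy-6-[5-(methoxymethoxy)-6,8,8-trimethyl-4-oxo-4H,8H-pyrano[2,3-f]chromen-3-yl]-2,2-dimethylchromane-3,4-diyl diacetate | COCOc1c(C)c2OC(C)(C)C=Cc2c2occ(-c3cc(O)c4OC(C)(C)[C@H](OC(C)=O)[C@@H](OC(C)=O)c4c3O)c(=O)c12
F7 | step 19 | (3R,4S)-5-hydroxy-6-[5-(methoxymethoxy)-6,8,8-trimethyl-4-oxo-4H,8H-pyrano[2,3-f]chromen-3-yl]-2,2-dimethyl-8-[(triisopropylsilyl)oxy]chromane-3,4-diyl diacetate | COCOc1c(C)c2OC(C)(C)C=Cc2c2occ(-c3cc(O[Si](C(C)C)(C(C)C)C(C)C)c4OC(C)(C)[C@H](OC(C)=O)[C@@H](OC(C)=O)c4c3O)c(=O)c12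
F8 | step 19 | 5'-O-triisopropylsilyl ether of 25 | Cc1c2c(c3oc4oc5c6c(c(O[Si](C(C)C)(C(C)C)C(C)C)cc5c4c(=O)c3c1OCOC)OC(C)(C)[C@H](OC(C)=O)[C@H]6OC(C)=O)C=CC(C)(C)O2
F9 | step 4 | 2-acetyl-3-hydroxy-4-methyl-5-[(2-methylbut-3-yn-2-yl)oxy]phenyl 4-methylbenzenesulfonate | CC(=O)c1c(O)c(C)c(OC(C)(C)C#C)cc1OS(=O)(=O)c1ccc(C)cc1
F10 | step 14 | (3R,4R)-2,2-dimethyl-8-[(triisopropylsilyl)oxy]chromane-3,4-diol (cis) | CC(C)[Si](Oc1cccc2[C@@H](O)[C@@H](O)C(C)(C)Oc12)(C(C)C)C(C)C
F11 | step 14 | (3S)-3-hydroxy-2,2-dimethyl-8-[(triisopropylsilyl)oxy]chroman-4-one | CC(C)[Si](Oc1cccc2C(=O)[C@@H](O)C(C)(C)Oc12)(C(C)C)C(C)C
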